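**Retrosynthetic overview**
- Target ⇐ methyl ketone at C17 (chelate-controlled chloromethyl addition, then epoxide closure) ⇐ C15 ketone (chelate-controlled reduction).
- Quaternary C12 and the C12–C14 bond ⇐ Carroll [3,3] rearrangement of a ring C allylic β-keto ester that carries a D-threonine-derived acyl unit.
- Ring C ⇐ aldol condensation of a cis-diacetyl cycloadduct (acetyl groups on C8 and C20).
- Rings B and D together ⇐ key intramolecular Diels–Alder reaction of a ring A diene with an enone tethered at C5 (sets C5, C8, C20, C21).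
- Ring A ⇐ (S)-pulegone by Favorskii contraction. Ring order: A (bought) → B + D (cycloaddition) → C (aldol).

Assumption: (S)-(−)-pulegone and O-benzyl-D-threonine are bought as the only sources of chirality, and carbon locants C1–C25 count the carbons in the order they are written in the target SMILES (ring A: C2–C6; ring B: C5, C6, C7, C8, C20, C21; ring C: C8, C10, C11, C12, C20; ring D: C5, C21–C24; methyls C1, C9, C13, C18, C25; side chain C14–C19).

**Route**

Step 1
Reactants: 1 (S)-(−)-pulegone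
Product: 3 methyl (5S)-5-methyl-2-(propan-2-ylidene)cyclopentane-1-carboxylate, via pulegone dibromide 2 (not isolated)
Conditions: Br2, Et2O, −10 °C; then NaOMe, MeOH, reflux
Reagents that add atoms: bromine, BrBr (its atoms stay only in 2); sodium methoxide, C[O-].[Na+]
Why: Favorskii ring contraction of the dibromide gives the cyclopentane ester regiospecifically; the methyl-bearing stereocentre (later C2) is bought and untouched.

Step 2
Reactants: 3 methyl (5S)-5-methyl-2-(propan-2-ylidene)cyclopentane-1-carboxylate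
Product: 4 methyl (2S)-2-methyl-5-oxocyclopentane-1-carboxylate
Conditions: O3, CH2Cl2/MeOH, −78 °C; then Me2S
Reagents that add atoms: ozone, [O-][O+]=O
Why: Ozonolysis of the only C=C gives the β-keto ester; the C2 methyl centre is not enolisable toward the ketone and is retained.

Step 3
Reactants: 4 methyl (2S)-2-methyl-5-oxocyclopentane-1-carboxylate
Product: 5 methyl (5S)-5-methyl-2-[(trifluoromethanesulfonyl)oxy]cyclopent-1-ene-1-carboxylate
Conditions: Tf2O, iPr2NEt, CH2Cl2, −78 °C
Reagents that add atoms: trifluoromethanesulfonic anhydride, O=S(=O)(OS(=O)(=O)C(F)(F)F)C(F)(F)F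
Why: O-sulfonylation of the β-keto ester enol gives the conjugated enol triflate (future C5=C6 with C7 as ester carbon).

Step 4
Reactants: 6 2,3-dibromoprop-1-ene; 7 allylmagnesium bromide
Product: 8 2-bromohexa-1,5-diene
Conditions: Et2O, 0 °C → rt
Reagents that add atoms: none
Why: Allylic substitution of the allylic bromide by the Grignard reagent (SN2 and SN2′ give the same product); the vinylic bromide does not react.

Step 5
Reactants: 8 2-bromohexa-1,5-diene; 5 methyl (5S)-5-methyl-2-[(trifluoromethanesulfonyl)oxy]cyclopent-1-ene-1-carboxylate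
Product: 11 methyl (5S)-2-(hexa-1,5-dien-2-yl)-5-methylcyclopent-1-ene-1-carboxylate, via hexa-1,5-dien-2-yllithium 9 (not isolated), via hexa-1,5-dien-2-ylzinc chloride 10 (not isolated)
Conditions: 8, tBuLi (2 equiv), THF, −78 °C; ZnCl2; then 5, Pd(PPh3)4 (5 mol %), THF, rt → 40 °C
Reagents that add atoms: tert-butyllithium, [Li]C(C)(C)C (Li only in 9); zinc chloride, Cl[Zn]Cl (Zn and Cl only in 10)
Why: Bromine–lithium exchange, transmetalation and Negishi cross-coupling with the activated β-triflyloxy enoate attach the C24–C21 tether at C5.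

Step 6
Reactants: 11 methyl (5S)-2-(hexa-1,5-dien-2-yl)-5-methylcyclopent-1-ene-1-carboxylate
Product: 12 [(5S)-2-(hexa-1,5-dien-2-yl)-5-methylcyclopent-1-en-1-yl]methanol
Conditions: iBu2AlH (2.2 equiv), CH2Cl2, −78 °C; aq. potassium sodium tartrate
Reagents that add atoms: none
Why: 1,2-Reduction of the conjugated ester to the allylic alcohol; the alkenes are inert.

Step 7
Reactants: 12 [(5S)-2-(hexa-1,5-dien-2-yl)-5-methylcyclopent-1-en-1-yl]methanol
Product: 13 (5S)-2-(hexa-1,5-dien-2-yl)-5-methylcyclopent-1-ene-1-carbaldehyde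
Conditions: MnO2, CH2Cl2, rt
Reagents that add atoms: none
Why: Chemoselective allylic oxidation to the enal (C7 aldehyde) without touching the isolated alkenes.

Step 8
Reactants: 13 (5S)-2-(hexa-1,5-dien-2-yl)-5-methylcyclopent-1-ene-1-carbaldehyde; 14 diethyl (3-oxobutan-2-yl)phosphonate
Product: 15 (3E)-4-[(5S)-2-(hexa-1,5-dien-2-yl)-5-methylcyclopent-1-en-1-yl]-3-methylbut-3-en-2-one
Conditions: NaH, THF, 0 → 40 °C
Reagents that add atoms: none
Why: Horner–Wadsworth–Emmons olefination gives the E-enone, which places the C9 methyl cis to C6 (inside) and the acetyl outside on the diene terminus C8.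

Step 9
Reactants: 15 (3E)-4-[(5S)-2-(hexa-1,5-dien-2-yl)-5-methylcyclopent-1-en-1-yl]-3-methylbut-3-en-2-one; 16 but-3-en-2-one
Product: 18 tricyclic diketone (rings A B D), via cross-metathesis enone 17 (not isolated)
Conditions: 16 (4 equiv), second-generation Hoveyda–Grubbs catalyst (C31H38Cl2N2ORu, 5 mol %), PhMe, 45 °C; then BHT, 105 °C
Reagents that add atoms: none
Why: Olefin cross-metathesis of the only monosubstituted alkene gives the E-enone, which undergoes the key intramolecular Diels–Alder reaction. The tether sits cis on C5, so ring D must be cis-fused; the two E-alkenes fix C8 (acetyl cis to C4) and trans H20/H21; the dienophile adds anti to the C2 methyl, setting C5, C8, C20 and C21.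

Step 10
Reactants: 18 tricyclic diketone (rings A B D)
Product: 20 tetracyclic enone (C10 ketone with C11=C12), via aldol adduct 19 (not isolated)
Conditions: KOH, MeOH, 60 °C
Reagents that add atoms: none
Why: Intramolecular aldol condensation: the methyl enolate of the C8 acetyl attacks the less hindered C12 ketone (the neopentyl C10 carbonyl is shielded), and the cis acetyl groups give cis-fused ring C.

Step 11
Reactants: 20 tetracyclic enone (C10 ketone with C11=C12)
Product: 21 allylic alcohol (10-OH cis to the C9 methyl)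
Conditions: NaBH4, CeCl3·7H2O, MeOH, −40 °C
Reagents that add atoms: none
Why: Luche 1,2-reduction; hydride attacks the face opposite the angular C9 methyl, so the C10 hydroxyl ends up cis to that methyl.

Step 12
Reactants: 22 O-benzyl-D-threonine
Product: 23 (2R,3S)-3-(benzyloxy)-2-hydroxybutanoic acid
Conditions: NaNO2, 1 M H2SO4, 0 °C → rt
Reagents that add atoms: water, O
Why: Diazotisation of the α-amino acid with net retention (double inversion through the α-lactone) turns the bought C2 centre into the future C16 carbinol.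

Step 13
Reactants: 23 (2R,3S)-3-(benzyloxy)-2-hydroxybutanoic acid
Product: 25 (2R,3S)-3-(benzyloxy)-2-(methoxymethoxy)butanoic acid, via methoxymethyl ester 24 (not isolated)
Conditions: MOMCl (2.5 equiv), iPr2NEt, CH2Cl2, 0 °C → rt; then LiOH, THF/H2O; HCl to pH 3
Reagents that add atoms: chloromethyl methyl ether, COCCl
Why: Acetal protection of the hydroxyl (a chelating group for later steps), then selective saponification of the labile methoxymethyl ester.

Step 14
Reactants: 25 (2R,3S)-3-(benzyloxy)-2-(methoxymethoxy)butanoic acid; 26 Meldrum's acid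
Product: 27 acyl Meldrum's acid
Conditions: DCC, DMAP, CH2Cl2, 0 °C
Reagents that add atoms: none
Why: Carbodiimide-mediated C-acylation of Meldrum's acid gives a thermal acylketene precursor without touching the α-stereocentre.

Step 15
Reactants: 21 allylic alcohol (10-OH cis to the C9 methyl); 27 acyl Meldrum's acid
Product: 31 side-chain ketone (C15 ketone with C10=C11), via acylketene 28 (not isolated), via allyl β-keto ester 29 (not isolated), via β-keto acid 30 (not isolated)
Conditions: PhMe, 110 °C; then xylenes, 150 °C (sealed tube)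
Reagents that add atoms: none
Why: Acylketene trapping by the alcohol, then Carroll rearrangement ([3,3]-sigmatropic) and decarboxylation. The suprafacial shift delivers C14 to C12 on the face of the former C10–O bond (cis to H20), so the quaternary centre forms with the C13 methyl cis to C21.

Step 16
Reactants: 31 side-chain ketone (C15 ketone with C10=C11)
Product: 32 C15 alcohol
Conditions: Zn(BH4)2, Et2O, −30 °C
Reagents that add atoms: none
Why: Chelation-controlled (Cram chelate between the C15 carbonyl and the C16 methoxymethoxy oxygen) hydride reduction gives the 15,16-anti arrangement.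

Step 17
Reactants: 32 C15 alcohol
Product: 33 bis(methoxymethyl) ether
Conditions: MOMCl, iPr2NEt, CH2Cl2, 40 °C
Reagents that add atoms: chloromethyl methyl ether, COCCl
Why: Acetal protection of the C15 hydroxyl so that only the C17 oxygen is oxidised later.

Step 18
Reactants: 33 bis(methoxymethyl) ether
Product: 34 saturated C17 alcohol
Conditions: H2 (4 atm), Pd/C (10 wt %), EtOAc/EtOH, rt
Reagents that add atoms: none
Why: Heterogeneous hydrogenation and hydrogenolysis reduce C10=C11 and C24=CH2 and cleave the benzyl ether. Hydrogen adds to C24 from the convex face of the cis-fused B/D system (the C4 side), placing the C25 methyl toward ring B; the hindered C6=C7 alkene survives.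

Step 19
Reactants: 34 saturated C17 alcohol
Product: 35 methyl ketone (C17 ketone)
Conditions: Dess–Martin periodinane, NaHCO3, CH2Cl2, rt
Reagents that add atoms: none
Why: Mild buffered oxidation of the only free hydroxyl gives the α-alkoxy methyl ketone without epimerising C16.

Step 20
Reactants: 35 methyl ketone (C17 ketone)
Product: 36 chlorohydrin
Conditions: ICH2Cl, iPrMgCl·LiCl, THF, −78 °C
Reagents that add atoms: chloroiodomethane, ClCI
Why: Chelation-controlled (Cram chelate through magnesium and the C16 methoxymethoxy oxygen) addition of the chloromethyl Grignard carbenoid attacks the ketone face next to H16 and sets C17.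

Step 21
Reactants: 36 chlorohydrin
Product: 38 CNP0393869.2, via chlorotriol 37 (not isolated)
Conditions: HCl (cat.), MeOH, 40 °C; then K2CO3, MeOH, 0 °C
Reagents that add atoms: none
Why: Acetal methanolysis frees the 15,16-diol, and Williamson-type closure (intramolecular SN2 of the tertiary alkoxide on CH2Cl) forms the epoxide with C17 unchanged.

**Compound list**
1 | (S)-(−)-pulegone, (5S)-5-methyl-2-(propan-2-ylidene)cyclohexan-1-one | C[C@H]1CCC(=C(C)C)C(=O)C1 | starting material
2 | pulegone dibromide, (5S)-2-bromo-2-(2-bromopropan-2-yl)-5-methylcyclohexan-1-one (C2 epimers) | C[C@H]1CCC(Br)(C(C)(C)Br)C(=O)C1 | intermediate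
3 | methyl (5S)-5-methyl-2-(propan-2-ylidene)cyclopentane-1-carboxylate (methyl pulegenate, C1 epimers) | C[C@H]1CCC(=C(C)C)C1C(=O)OC | intermediate
4 | methyl (2S)-2-methyl-5-oxocyclopentane-1-carboxylate (C1 epimers) | C[C@H]1CCC(=O)C1C(=O)OC | intermediate
5 | methyl (5S)-5-methyl-2-[(trifluoromethanesulfonyl)oxy]cyclopent-1-ene-1-carboxylate | C[C@H]1CCC(OS(=O)(=O)C(F)(F)F)=C1C(=O)OC | intermediate
6 | 2,3-dibromoprop-1-ene | C=C(Br)CBr | starting material
7 | allylmagnesium bromide | C=CC[Mg]Br | starting material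
8 | 2-bromohexa-1,5-diene | C=CCCC(Br)=C | intermediate
9 | hexa-1,5-dien-2-yllithium | [Li]C(=C)CCC=C | intermediate
10 | hexa-1,5-dien-2-ylzinc chloride | Cl[Zn]C(=C)CCC=C | intermediate
11 | methyl (5S)-2-(hexa-1,5-dien-2-yl)-5-methylcyclopent-1-ene-1-carboxylate | C[C@H]1CCC(C(=C)CCC=C)=C1C(=O)OC | intermediate
12 | [(5S)-2-(hexa-1,5-dien-2-yl)-5-methylcyclopent-1-en-1-yl]methanol | C[C@H]1CCC(C(=C)CCC=C)=C1CO | intermediate
13 | (5S)-2-(hexa-1,5-dien-2-yl)-5-methylcyclopent-1-ene-1-carbaldehyde | C[C@H]1CCC(C(=C)CCC=C)=C1C=O | intermediate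
14 | diethyl (3-oxobutan-2-yl)phosphonate | CCOP(=O)(OCC)C(C)C(C)=O | starting material
15 | (3E)-4-[(5S)-2-(hexa-1,5-dien-2-yl)-5-methylcyclopent-1-en-1-yl]-3-methylbut-3-en-2-one | C[C@H]1CCC(C(=C)CCC=C)=C1/C=C(\C)C(C)=O | intermediate
16 | but-3-en-2-one (methyl vinyl ketone) | CC(=O)C=C | starting material
17 | cross-metathesis enone, (3E)-7-{(3S)-3-methyl-2-[(1E)-2-methyl-3-oxobut-1-en-1-yl]cyclopent-1-en-1-yl}octa-3,7-dien-2-one | C[C@H]1CCC(C(=C)CC/C=C/C(C)=O)=C1/C=C(\C)C(C)=O | intermediate
18 | tricyclic diketone, rings A B D: C6=C7, C8 carries CH3 and acetyl, C20 carries acetyl, C24=CH2; acetyl groups cis to each other and to C4, H20 and H21 trans, ring D cis-fused, C2 C5 C8 C20 C21 arranged as in the target | C[C@H]1CC[C@@]23C1=C[C@@](C)(C(C)=O)[C@@H](C(C)=O)[C@@H]2CCC3=C | intermediate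
19 | aldol adduct: ring C closed, C10 ketone, C12 carries OH and CH3 (C12 epimers) | C[C@H]1CC[C@@]23C1=C[C@@]1(C)C(=O)CC(C)(O)[C@H]1[C@@H]2CCC3=C | intermediate
20 | tetracyclic enone: C10 ketone, C11=C12 with CH3 on C12, C6=C7, C24=CH2, rings B/C cis-fused | C[C@H]1CC[C@@]23C1=C[C@@]1(C)C(=O)C=C(C)[C@H]1[C@@H]2CCC3=C | intermediate
21 | allylic alcohol: as 20 with C10 CH–OH, hydroxyl cis to the C9 methyl | C[C@H]1CC[C@@]23C1=C[C@@]1(C)[C@H](O)C=C(C)[C@H]1[C@@H]2CCC3=C | intermediate
22 | O-benzyl-D-threonine, (2R,3S)-2-amino-3-(benzyloxy)butanoic acid | C[C@@H]([C@H](C(=O)O)N)OCc1ccccc1 | starting material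
23 | (2R,3S)-3-(benzyloxy)-2-hydroxybutanoic acid | C[C@@H]([C@H](C(=O)O)O)OCc1ccccc1 | intermediate
24 | methoxymethyl (2R,3S)-3-(benzyloxy)-2-(methoxymethoxy)butanoate | C[C@@H]([C@H](C(=O)OCOC)OCOC)OCc1ccccc1 | intermediate
25 | (2R,3S)-3-(benzyloxy)-2-(methoxymethoxy)butanoic acid | C[C@@H]([C@H](C(=O)O)OCOC)OCc1ccccc1 | intermediate
26 | Meldrum's acid, 2,2-dimethyl-1,3-dioxane-4,6-dione | CC1(C)OC(=O)CC(=O)O1 | starting material
27 | acyl Meldrum's acid, 5-[(2R,3S)-3-(benzyloxy)-1-hydroxy-2-(methoxymethoxy)butylidene]-2,2-dimethyl-1,3-dioxane-4,6-dione | C[C@@H]([C@H](C(O)=C1C(=O)OC(C)(C)OC1=O)OCOC)OCc1ccccc1 | intermediate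
28 | acylketene, (4R,5S)-5-(benzyloxy)-4-(methoxymethoxy)hex-1-ene-1,3-dione | C[C@@H]([C@H](C(=O)C=C=O)OCOC)OCc1ccccc1 | intermediate
29 | allyl β-keto ester: C10 ester of 21 with the 3-oxo acid derived from 28 | C[C@H]1CC[C@@]23C1=C[C@@]1(C)[C@H](OC(=O)CC(=O)[C@H](OCOC)[C@H](C)OCc4ccccc4)C=C(C)[C@H]1[C@@H]2CCC3=C | intermediate
30 | β-keto acid: C12 quaternary (CH3 cis to C21), C14 carries CO2H (C14 epimers), C10=C11 | C[C@H]1CC[C@@]23C1=C[C@@]1(C)C=C[C@](C)(C(C(=O)O)C(=O)[C@H](OCOC)[C@H](C)OCc4ccccc4)[C@H]1[C@@H]2CCC3=C | intermediate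
31 | side-chain ketone: C12 carries CH3 and C14H2–C15(=O)–C16H(OMOM)–C17H(OBn)–C18H3; C10=C11, C6=C7, C24=CH2 | C[C@H]1CC[C@@]23C1=C[C@@]1(C)C=C[C@](C)(CC(=O)[C@H](OCOC)[C@H](C)OCc4ccccc4)[C@H]1[C@@H]2CCC3=C | intermediate
32 | C15 alcohol: as 31 with C15 CH–OH, 15,16-anti as in the target | C[C@H]1CC[C@@]23C1=C[C@@]1(C)C=C[C@](C)(C[C@H](O)[C@H](OCOC)[C@H](C)OCc4ccccc4)[C@H]1[C@@H]2CCC3=C | intermediate
33 | bis(methoxymethyl) ether: as 32 with C15 OMOM | C[C@H]1CC[C@@]23C1=C[C@@]1(C)C=C[C@](C)(C[C@H](OCOC)[C@H](OCOC)[C@H](C)OCc4ccccc4)[C@H]1[C@@H]2CCC3=C | intermediate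
34 | saturated C17 alcohol: rings as in the target (C24 methyl as in the target), C15 and C16 OMOM, C17 CH(OH)CH3 | C[C@H]1CC[C@@]23C1=C[C@@]1(C)CC[C@](C)(C[C@H](OCOC)[C@H](OCOC)[C@H](C)O)[C@H]1[C@@H]2CC[C@@H]3C | intermediate
35 | methyl ketone: as 34 with C17 ketone | C[C@H]1CC[C@@]23C1=C[C@@]1(C)CC[C@](C)(C[C@H](OCOC)[C@H](OCOC)C(C)=O)[C@H]1[C@@H]2CC[C@@H]3C | intermediate
36 | chlorohydrin: C17 carries OH, CH3 and CH2Cl, configured as in the target | C[C@H]1CC[C@@]23C1=C[C@@]1(C)CC[C@](C)(C[C@H](OCOC)[C@H](OCOC)[C@](O)(C)CCl)[C@H]1[C@@H]2CC[C@@H]3C | intermediate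
37 | chlorotriol: as 36 with free C15 and C16 hydroxyls | C[C@H]1CC[C@@]23C1=C[C@@]1(C)CC[C@](C)(C[C@H](O)[C@H](O)[C@](O)(C)CCl)[C@H]1[C@@H]2CC[C@@H]3C | intermediate
38 | CNP0393869.2, (2S,5S,8R,12R,15S,16S,17S,20R,21S,24S) by the carbon-order locants | C[C@H]1CC[C@@]23C1=C[C@@]1(C)CC[C@](C)(C[C@H](O)[C@H](O)[C@]4(C)CO4)[C@H]1[C@@H]2CC[C@@H]3C | target

**Step count**
Total: 21 steps. Longest linear sequence: 17 steps (steps 1–3, 5–11, 15–21, from 1).

**Three steps most likely to fail, with fallbacks**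

Step 9 (cross-metathesis and intramolecular Diels–Alder). The diene is electron-poor and carries an inside substituent at each terminus, so a 6π-electrocyclisation or a 1,5-hydrogen shift of the conjugated triene may compete, and facial control rests on the C2 methyl alone. Fallback from 15 back to 18: cleave the monosubstituted alkene of 15 (OsO4 cat., NaIO4, 2,6-lutidine, dioxane/H2O) to the keto aldehyde F1. Condense F1 with methyl acetoacetate (piperidine, AcOH, CH2Cl2, 0 °C → rt) to the alkylidene acetoacetate F2, whose doubly activated dienophile should cyclise at room temperature to the keto ester cycloadduct F3. Krapcho dealkoxycarbonylation (LiCl, wet DMSO, 140 °C) then returns 18; any C20 epimer converges under the basic conditions of step 10.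

Step 10 (aldol regiochemistry). The other methyl ketone could enolise and attack C10, giving the isomeric cyclopentenone. Fallback from 15 back to 20: run the metathesis of step 9 with methyl acrylate in place of 16 to give the metathesis enoate F4, which cyclises in the same way to the keto ester cycloadduct F5. F5 has a single methyl ketone, so KOtBu (THF, 0 °C) can only close ring C by Claisen condensation onto the ester, giving the cyclopentane-1,3-dione F6. O-Triflation at the less hindered C12 oxygen (Tf2O, Et3N, CH2Cl2, −78 °C) gives the enol triflate F7, and Me2CuLi (Et2O, −78 °C) replaces the triflate by methyl to give 20.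

Step 15 (Carroll rearrangement forming a quaternary centre). Thermal elimination of the hindered allylic ester to a diene may outrun the [3,3] shift. Fallback from 20 (using 25) back to 31: treat acid 25 with MeLi (2.2 equiv, Et2O, −78 → 0 °C) to give the methyl ketone F8, and convert F8 (LiN(iPr)2, Me3SiCl, THF, −78 °C) into the silyl enol ether F9. Mukaiyama–Michael addition of F9 to enone 20 (Me3SiOTf cat., CH2Cl2, −78 °C) forms the C12–C14 bond intermolecularly from the convex face, anti to C21, and leaves the C10 oxygen as the silyl enol ether adduct F10. CsF with PhNTf2 converts F10 into the C10 enol triflate F11, and Pd(OAc)2/PPh3 with HCO2H/Bu3N reduces F11 to the C10=C11 alkene 31.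

**Further compounds**
F1 | step 9 | keto aldehyde, 4-{(3S)-3-methyl-2-[(1E)-2-methyl-3-oxobut-1-en-1-yl]cyclopent-1-en-1-yl}pent-4-enal | C[C@H]1CCC(C(=C)CCC=O)=C1/C=C(\C)C(C)=O
F2 | step 9 | alkylidene acetoacetate, methyl 2-acetyl-6-{(3S)-3-methyl-2-[(1E)-2-methyl-3-oxobut-1-en-1-yl]cyclopent-1-en-1-yl}hepta-2,6-dienoate | C[C@H]1CCC(C(=C)CCC=C(C(C)=O)C(=O)OC)=C1/C=C(\C)C(C)=O
F3 | step 9 | keto ester cycloadduct: as 18 with C20 carrying acetyl and CO2CH3 (C20 epimers) | C[C@H]1CC[C@@]23C1=C[C@@](C)(C(C)=O)C(C(C)=O)(C(=O)OC)[C@@H]2CCC3=C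
F4 | step 10 | metathesis enoate, methyl (2E)-6-{(3S)-3-methyl-2-[(1E)-2-methyl-3-oxobut-1-en-1-yl]cyclopent-1-en-1-yl}hepta-2,6-dienoate | C[C@H]1CCC(C(=C)CC/C=C/C(=O)OC)=C1/C=C(\C)C(C)=O
F5 | step 10 | keto ester cycloadduct: as 18 with CO2CH3 in place of the C20 acetyl | C[C@H]1CC[C@@]23C1=C[C@@](C)(C(C)=O)[C@@H](C(=O)OC)[C@@H]2CCC3=C
F6 | step 10 | cyclopentane-1,3-dione: ring C with C10 and C12 ketones | C[C@H]1CC[C@@]23C1=C[C@@]1(C)C(=O)CC(=O)[C@H]1[C@@H]2CCC3=C
F7 | step 10 | enol triflate: C10 ketone, C11=C12 with OSO2CF3 on C12 | C[C@H]1CC[C@@]23C1=C[C@@]1(C)C(=O)C=C(OS(=O)(=O)C(F)(F)F)[C@H]1[C@@H]2CCC3=C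
F8 | step 15 | methyl ketone, (3R,4S)-4-(benzyloxy)-3-(methoxymethoxy)pentan-2-one | C[C@@H]([C@H](C(C)=O)OCOC)OCc1ccccc1
F9 | step 15 | silyl enol ether, {[(3R,4S)-4-(benzyloxy)-3-(methoxymethoxy)pent-1-en-2-yl]oxy}trimethylsilane | C[C@@H]([C@H](C(=C)O[Si](C)(C)C)OCOC)OCc1ccccc1
F10 | step 15 | silyl enol ether adduct: as 31 with OSi(CH3)3 on C10 | C[C@H]1CC[C@@]23C1=C[C@@]1(C)C(O[Si](C)(C)C)=C[C@](C)(CC(=O)[C@H](OCOC)[C@H](C)OCc4ccccc4)[C@H]1[C@@H]2CCC3=C
F11 | step 15 | C10 enol triflate: as 31 with OSO2CF3 on C10 | C[C@H]1CC[C@@]23C1=C[C@@]1(C)C(OS(=O)(=O)C(F)(F)F)=C[C@](C)(CC(=O)[C@H](OCOC)[C@H](C)OCc4ccccc4)[C@H]1[C@@H]2CCC3=C
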